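Target is what these flasks are run for, and at 45 °C and 3.00 h it reads lower from the bigger substrate charge.

| flask | substrate | partner | temperature | remark | time |
|---|---|---|---|---|---|
| Wednesday's | 0.063 M (fed, over 2.5 h) | 0.10 M | 45 °C | run made earlier |  |
| Sunday's | 0.086 M (fed, over 2.5 h) | 0.10 M | 70 °C | run made earlier |  |
| Tuesday's | 0.17 M (fed, over 2.5 h) | 0.10 M | 45 °C | run made earlier |  |
| alder | 0.050 M (fed, over 2.5 h) | 0.100 M | 90 °C |  | 6.0 h |
| ash | 0.15 M (fed, over 2.5 h) | 0.100 M | 50 °C |  | 6.0 h |
| larch | 0.050 M (fed, over 2.5 h) | 0.100 M | 50 °C |  | 6.0 h |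
| oak | 0.15 M (fed, over 2.5 h) | 0.100 M | 90 °C |  | 6.0 h |

Wednesday's run (percent of the substrate charged)

| time / h | target / % | substrate / % |
|---|---|---|
| 0.667 | 1 | 19 |
| 1.33 | 7 | 27 |
| 2.00 | 17 | 33 |
| 2.50 | 28 | 30 |
| 3.00 | 30 | 14 |

Sunday's run (percent of the substrate charged)

| time / min | target / % | substrate / % |
|---|---|---|
| 15.0 | 3 | 3 |
| 30.0 | 9 | 2 |
| 40.0 | 12 | 3 |
| 60.0 | 18 | 5 |

Tuesday's run (percent of the substrate charged)

| time / h | target / % | substrate / % |
|---|---|---|
| 0.250 | 0 | 12 |
| 0.833 | 2 | 20 |
| 1.33 | 8 | 25 |
| 2.00 | 15 | 28 |
| 3.00 | 19 | 12 |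

(each reading ± 2 percentage points)

- the numbers in the tables scatter with a standard deviation of 2 percentage points
- a reading or a percentage of target counts all its forms, free or not
- percentages count the whole charge, also what has not yet gone in

- ranking by amount of target, in percent of the substrate charged, from high to low, at 6.0 h (alder / ash / larch / oak)
- the amount of target, in percent of the substrate charged of the flask you put first, at 6.0 h
- the amount of target, in percent of the substrate charged of the flask you put last, at 6.0 h

Each flask starts with partner, and substrate runs in steadily over 2.5 h. In Wednesday's run at 3.00 h, with the feed over, target reads 30% and substrate 14%, so 56.0% of the charge is neither. I call target against that remainder the odds, and I multiply the odds by the charge. That gives 0.0337 M for Wednesday's run and 0.0468 M for Tuesday's, both read through a scatter of 2 percentage points. Their mean, 0.0403 M, is my break-even charge: the substrate charge at which target and the rest of the reacted substrate come out even, at 45 °C with partner and feed time held. It is a selectivity factor in concentration units, and target's share is then break-even over break-even plus charge.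

After the feed, Wednesday's substrate reads as halving in about 0.455 h. At that pace about 0.145% would remain by 6.0 h, so I expect finished flasks.

My reckoning gives larch 44.6% and ash 21.2%. As an estimate I expect both higher: they are reckoned at 45 °C, the flasks stand at 50 °C, and Sunday's run at 70 °C, with 40.0% fed at 60.0 min, reads 0.0911 M, more than my break-even. No run stands near 90 °C, so of the four places I commit to larch above ash. Leave the charges alone.

The forecast says alder > oak > larch > ash, from 66% down to 27%: “Hotter conditions also seem to help”.

The flasks give larch > alder > oak > ash, from 52.8% down to 31.1%. Alder reaches 49.0%, and at 6.00 h it holds 50.1% as decomposed reagent, against 11.0% in larch. Reckoned back, the break-even charge is 0.0560 M in larch and 0.0678 M in ash, both above my 0.0403 M.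

    crystals ⇌ target, rate k1*(cs1 - [target]) while solid is left; crystals form when [target] > cs1 (solubility = 6.50 mM, k = 0.0200 s⁻¹)
    intermediate → decomposed reagent (k = 1.80 × 10⁻⁴ s⁻¹, Ea = 92.0 kJ mol⁻¹)
    substrate + intermediate → side product (k = 0.0380 M⁻¹ s⁻¹, Ea = 46.0 kJ mol⁻¹)
    partner + intermediate → target (k = 0.0100 M⁻¹ s⁻¹, Ea = 53.0 kJ mol⁻¹)
    substrate → intermediate (k = 4.20 × 10⁻⁴ s⁻¹, Ea = 94.0 kJ mol⁻¹)
    (constants at 50 °C)

Take a flask like ash but with 0.60 M of substrate. Ash's break-even charge gives it 10.2%. The computed flask ends at 11.3% target and 85.3% side product.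

The numbers in the tables come from a simulation for an exercise; scatter was added.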